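**Plan**

1. Retrosynthetic cuts: the C19 ester and C7 acetate (functional-group level); C14=C15 and C12=C13 of the diene (Wittig, cross-metathesis); C4–C18 together with C5–H (reductive methylation of a ring A C4=C5 enoate); C6–C7 (ring B); C5–C6 (methyl coupling); C3–C4 and C4–C5 (ring A from a β-keto ester); C10–C20 and C10–C1 (enolate alkylations). This leads back to (R)-carvone, whose two enone carbons are excised.
2. Forward order: (R)-carvone is alkylated twice at the future C10, then its ring is cut open oxidatively so that only C5, C9–C12 and the isopropenyl carbons (C7, C8, C17) remain. Ring A is built on the C5 acid, ring B is closed by C6–C7, and C4/C5, the C7 acetate and the diene follow.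
3. Enabling feature: with a C4=C5 double bond in ring A, the C6 methyl is the γ-carbon of the C19 ester (a vinylogous donor). C7 is the carbonyl carbon of an α-methylene aldehyde (C8=C17, no α-hydrogen) held on C9, and C5–C10–C9–C8 make the closure six-membered.
4. Stereochemistry: C9 comes from carvone; C10 from alkylation anti to the isopropenyl group on the carvone ring; C7 from the chair transition state of the ring closure followed by Mitsunobu inversion with acetic acid; C5 and C4 from axial protonation and equatorial methylation in the reductive alkylation; 12E from the cross-metathesis.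

Key step: step 11

Remark: atoms carry labdane numbers (ring A C1–C5/C10, ring B C5–C10, side chain C11–C16, exocyclic methylene C17, 4α-methyl C18, carboxyl C19, 10-methyl C20); α is the face opposite the C20 methyl group.

**Route**

Step 1
Reactants: 1 (R)-(−)-carvone; 2 1-chloro-3-iodopropane
Product: 3 (5R,6S)-6-(3-chloropropyl)-2-methyl-5-(prop-1-en-2-yl)cyclohex-2-en-1-one (major trans epimer)
Conditions: LiN(i-Pr)2, THF, −78 °C; then 2, DMPU, −78 → −20 °C
Reagents that add atoms: none
Why: Kinetic α′-deprotonation of the enone and SN2 alkylation of the lithium enolate at the iodide end (ketone enolate alkylation) should attach C1–C3; the new centre is re-enolised in step 2, so its configuration is of no consequence.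

Step 2
Reactants: 3 (5R,6S)-6-(3-chloropropyl)-2-methyl-5-(prop-1-en-2-yl)cyclohex-2-en-1-one
Product: 4 (5S,6R)-6-(3-chloropropyl)-2,6-dimethyl-5-(prop-1-en-2-yl)cyclohex-2-en-1-one
Conditions: LiN(i-Pr)2, THF, −78 °C; then MeI, −78 → 0 °C
Reagents that add atoms: iodomethane, CI
Why: Enolate alkylation in which methyl iodide should enter the tetrasubstituted enolate anti to the neighbouring isopropenyl group (cyclic 1,2-induction, well precedented for 6-substituted carvones), setting the quaternary C10 with methyl trans and chloropropyl cis to the isopropenyl group.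

Step 3
Reactants: 4 (5S,6R)-6-(3-chloropropyl)-2,6-dimethyl-5-(prop-1-en-2-yl)cyclohex-2-en-1-one
Product: 5 (1R,3R,4S,6R)-3-(3-chloropropyl)-1,3-dimethyl-4-(prop-1-en-2-yl)-7-oxabicyclo[4.1.0]heptan-2-one
Conditions: 30% H2O2, NaOH, MeOH, 0 °C
Reagents that add atoms: hydrogen peroxide, OO
Why: Weitz–Scheffer nucleophilic epoxidation should touch only the electron-poor enone double bond and spare the isopropenyl group; the oxirane is expected anti to the isopropenyl group and both its stereocentres are destroyed in step 4.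

Step 4
Reactants: 5 (1R,3R,4S,6R)-3-(3-chloropropyl)-1,3-dimethyl-4-(prop-1-en-2-yl)-7-oxabicyclo[4.1.0]heptan-2-one
Product: 6 (2R,3S)-2-(3-chloropropyl)-2-methyl-5-oxo-3-(prop-1-en-2-yl)pentanoic acid
Conditions: H5IO6 (2.5 equiv), THF/H2O, 0 °C → rt
Reagents that add atoms: water, O
Why: Acid-promoted opening of the epoxide to the α,β-dihydroxy ketone and Malaprade-type periodate cleavage of both the glycol and the resulting 1,2-dicarbonyl unit should excise the old enone α-carbon and its methyl as acetic acid, leaving C5 as the acid and C12 as the aldehyde with C9 and C10 untouched.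

Step 5
Reactants: 6 (2R,3S)-2-(3-chloropropyl)-2-methyl-5-oxo-3-(prop-1-en-2-yl)pentanoic acid
Product: 7 (2R,3S)-2-(3-chloropropyl)-2-methyl-3-(prop-1-en-2-yl)hex-5-enoic acid
Conditions: Ph3PCH3Br, KN(SiMe3)2 (3 equiv each), THF, 0 °C → rt; aq. citric acid
Reagents that add atoms: methylenetriphenylphosphorane, C=P(c1ccccc1)(c1ccccc1)c1ccccc1
Why: Wittig methylenation of the aldehyde (the carboxylate is inert) should give the terminal alkene that masks the side chain through the later dissolving-metal step; no stereocentre is formed or put at risk.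

Step 6
Reactants: 7 (2R,3S)-2-(3-chloropropyl)-2-methyl-3-(prop-1-en-2-yl)hex-5-enoic acid; 8 Meldrum's acid; 9 2-(trimethylsilyl)ethanol
Product: 11 2-(trimethylsilyl)ethyl (4R,5S)-4-(3-chloropropyl)-4-methyl-3-oxo-5-(prop-1-en-2-yl)oct-7-enoate, via acyl Meldrum's acid 10 (not isolated)
Conditions: 8, DCC, DMAP, CH2Cl2, 0 °C → rt; filtration; then 9, toluene, 100 °C
Reagents that add atoms: none
Why: Oikawa–Yonemitsu β-keto ester synthesis (C-acylation of Meldrum's acid, then thermal alcoholysis through the acylketene) should add C4 and C19 as a 2-(trimethylsilyl)ethyl ester without touching C10.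

Step 7
Reactants: 11 2-(trimethylsilyl)ethyl (4R,5S)-4-(3-chloropropyl)-4-methyl-3-oxo-5-(prop-1-en-2-yl)oct-7-enoate
Product: 12 2-(trimethylsilyl)ethyl (3R)-3-methyl-3-[(3S)-2-methylhexa-1,5-dien-3-yl]-2-oxocyclohexane-1-carboxylate (C4 epimers and enol)
Conditions: K2CO3, NaI (0.2 equiv), acetone, reflux
Reagents that add atoms: none
Why: Intramolecular C-alkylation of the β-keto ester enolate by the primary chloride (6-(enolendo)-exo-tet, Finkelstein activation) should close ring A between C3 and C4; C4 is an enolisable centre of no consequence.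

Step 8
Reactants: 12 2-(trimethylsilyl)ethyl (3R)-3-methyl-3-[(3S)-2-methylhexa-1,5-dien-3-yl]-2-oxocyclohexane-1-carboxylate
Product: 13 2-(trimethylsilyl)ethyl (3R)-3-methyl-3-[(3S)-2-methylhexa-1,5-dien-3-yl]-2-{[(trifluoromethyl)sulfonyl]oxy}cyclohex-1-ene-1-carboxylate
Conditions: NaH, Et2O, 0 °C; then Tf2O, −78 → 0 °C
Reagents that add atoms: trifluoromethanesulfonic anhydride, O=S(=O)(OS(=O)(=O)C(F)(F)F)C(F)(F)F
Why: O-sulfonylation of the sodium enolate of the β-keto ester (enol triflate formation) can only occur toward C4 because C10 is quaternary.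

Step 9
Reactants: 13 2-(trimethylsilyl)ethyl (3R)-3-methyl-3-[(3S)-2-methylhexa-1,5-dien-3-yl]-2-{[(trifluoromethyl)sulfonyl]oxy}cyclohex-1-ene-1-carboxylate
Product: 14 2-(trimethylsilyl)ethyl (3R)-2,3-dimethyl-3-[(3S)-2-methylhexa-1,5-dien-3-yl]cyclohex-1-ene-1-carboxylate
Conditions: MeMgBr, Fe(acac)3 (5 mol %), THF/NMP, −30 °C
Reagents that add atoms: methylmagnesium bromide, C[Mg]Br
Why: Iron-catalysed cross-coupling of the alkenyl triflate with the methyl Grignard reagent (Kumada-type) should install C6 as the β-methyl group of the enoate, esters being tolerated at this temperature.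

Step 10
Reactants: 14 2-(trimethylsilyl)ethyl (3R)-2,3-dimethyl-3-[(3S)-2-methylhexa-1,5-dien-3-yl]cyclohex-1-ene-1-carboxylate
Product: 16 2-(trimethylsilyl)ethyl (3R)-3-[(3R)-2-formylhexa-1,5-dien-3-yl]-2,3-dimethylcyclohex-1-ene-1-carboxylate, via allylic alcohol 15 (not isolated)
Conditions: SeO2 (0.5 equiv), t-BuOOH, CH2Cl2, rt; aqueous wash; then MnO2, CH2Cl2, rt
Reagents that add atoms: selenium dioxide, O=[Se]=O; tert-butyl hydroperoxide, CC(C)(C)OO
Why: Riley allylic oxidation (ene reaction, then [2,3]-sigmatropic shift) should occur at the methyl group of the electron-rich 1,1-disubstituted isopropenyl alkene in preference to the monosubstituted allyl and electron-poor enoate alkenes, and MnO2 should take the primary allylic alcohol on to the α-methylene aldehyde (C7).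

Step 11
Reactants: 16 2-(trimethylsilyl)ethyl (3R)-3-[(3R)-2-formylhexa-1,5-dien-3-yl]-2,3-dimethylcyclohex-1-ene-1-carboxylate
Product: 17 2-(trimethylsilyl)ethyl (4aR,5R,7S)-7-hydroxy-4a-methyl-6-methylidene-5-(prop-2-en-1-yl)-2,3,4,4a,5,6,7,8-octahydronaphthalene-1-carboxylate (7β-alcohol)
Conditions: pre-formed Al(OC6H3-2,6-Ph2)3 (ATPH, 3.3 equiv), toluene, −78 °C; then lithium 2,2,6,6-tetramethylpiperidide (2.3 equiv), THF, −78 °C, 0.01 M; aq. HCl
Reagents that add atoms: none
Why: The aluminium phenoxide binds both carbonyl groups, the hindered amide removes a proton from the C6 methyl group (the only hydrogen-bearing γ-position of the enoate), and the extended enolate adds through C6 to the C7 aldehyde carbon, after which protonation returns the conjugated C4=C5 enoate. The closest known reaction type is the ATPH-directed vinylogous aldol addition of β-methyl enoates to aldehydes, which is also known in intramolecular form. Ring B closes by a 6-(enolendo)-exo-trig attack that forms C6–C7, with C5, C10, C9 and C8 as the tether. The new stereocentre C7 is controlled by the C9/C10 centres through a chair-like transition state with the C10 methyl axial and C11 equatorial, in which the bulky aluminium-bound oxygen lies equatorial and away from the second aluminium phenoxide on the ester, so the 7β-alcohol is expected. The step needs γ- over α-attack, secured by the shielding of C4 by the ester-bound aluminium phenoxide and by the strain of the bridged bicyclo[3.3.1] α-adduct, and 1,2- over 1,4-addition to the enal, secured by ring size since attack at C17 would need an eight-membered ring. The aldehyde cannot enolise because C8 carries no hydrogen, so no self-condensation competes.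

Step 12
Reactants: 17 2-(trimethylsilyl)ethyl (4aR,5R,7S)-7-hydroxy-4a-methyl-6-methylidene-5-(prop-2-en-1-yl)-2,3,4,4a,5,6,7,8-octahydronaphthalene-1-carboxylate
Product: 18 2-(trimethylsilyl)ethyl (1S,4aR,5R,7S,8aR)-7-hydroxy-1,4a-dimethyl-6-methylidene-5-(prop-2-en-1-yl)decahydronaphthalene-1-carboxylate
Conditions: Li (5 equiv), NH3/THF, t-BuOH (1 equiv), −78 °C; isoprene; then MeI (excess), −78 → −33 °C; H2O
Reagents that add atoms: iodomethane, CI
Why: Dissolving-metal conjugate reduction of the enoate and methylation of the resulting ester enolate (Birch-type reductive alkylation) should protonate C5 axially to the trans-decalin (H anti to the C10 methyl) and bring methyl iodide onto the exocyclic C4 enolate from the equatorial α-face, away from the axial C10 methyl, so the ester ends axial (C19) as in the target.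

Step 13
Reactants: 18 2-(trimethylsilyl)ethyl (1S,4aR,5R,7S,8aR)-7-hydroxy-1,4a-dimethyl-6-methylidene-5-(prop-2-en-1-yl)decahydronaphthalene-1-carboxylate
Product: 19 2-(trimethylsilyl)ethyl (1S,4aR,5R,7R,8aR)-7-(acetyloxy)-1,4a-dimethyl-6-methylidene-5-(prop-2-en-1-yl)decahydronaphthalene-1-carboxylate
Conditions: PPh3, DIAD, AcOH (3 equiv each), THF, 0 °C → rt
Reagents that add atoms: acetic acid, CC(=O)O
Why: Mitsunobu esterification, in which SN2 displacement of the equatorial 7β-oxyphosphonium group by acetate should invert C7 and deliver the axial 7α-acetate in the same operation.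

Step 14
Reactants: 19 2-(trimethylsilyl)ethyl (1S,4aR,5R,7R,8aR)-7-(acetyloxy)-1,4a-dimethyl-6-methylidene-5-(prop-2-en-1-yl)decahydronaphthalene-1-carboxylate; 20 methacrolein
Product: 21 2-(trimethylsilyl)ethyl (1S,4aR,5R,7R,8aR)-7-(acetyloxy)-1,4a-dimethyl-6-methylidene-5-[(2E)-3-methyl-4-oxobut-2-en-1-yl]decahydronaphthalene-1-carboxylate
Conditions: second-generation Hoveyda–Grubbs catalyst (5 mol %), 20 (10 equiv), CH2Cl2, 40 °C
Reagents that add atoms: none
Why: Olefin cross-metathesis of the reactive terminal alkene with methacrolein should give the trisubstituted (E)-enal under thermodynamic control, while the hindered 1,1-disubstituted C8(17) alkene stays out.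

Step 15
Reactants: 21 2-(trimethylsilyl)ethyl (1S,4aR,5R,7R,8aR)-7-(acetyloxy)-1,4a-dimethyl-6-methylidene-5-[(2E)-3-methyl-4-oxobut-2-en-1-yl]decahydronaphthalene-1-carboxylate
Product: 22 2-(trimethylsilyl)ethyl (1S,4aR,5R,7R,8aR)-7-(acetyloxy)-1,4a-dimethyl-6-methylidene-5-[(2E)-3-methylpenta-2,4-dien-1-yl]decahydronaphthalene-1-carboxylate
Conditions: Ph3PCH3Br, KN(SiMe3)2 (1.2 equiv each), THF, −78 → 0 °C
Reagents that add atoms: methylenetriphenylphosphorane, C=P(c1ccccc1)(c1ccccc1)c1ccccc1
Why: Wittig methylenation of the enal (1,2-addition) should complete the diene without touching the C12=C13 geometry, the aldehyde reacting far faster than the hindered acetate or the ester.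

Step 16
Reactants: 22 2-(trimethylsilyl)ethyl (1S,4aR,5R,7R,8aR)-7-(acetyloxy)-1,4a-dimethyl-6-methylidene-5-[(2E)-3-methylpenta-2,4-dien-1-yl]decahydronaphthalene-1-carboxylate
Product: 23 (1S,4aR,5R,7R,8aR)-7-(acetyloxy)-1,4a-dimethyl-6-methylidene-5-[(2E)-3-methylpenta-2,4-dien-1-yl]decahydronaphthalene-1-carboxylic acid (CNP0135450.1)
Conditions: Bu4NF, THF, 0 °C → rt; aq. NH4Cl
Reagents that add atoms: none
Why: Fluoride-induced fragmentation of the 2-(trimethylsilyl)ethyl ester (attack at silicon, β-elimination) should free the hindered axial C19 acid remote from the congested carbonyl, under conditions expected to spare the allylic acetate and the diene.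

**Compound list**

1 | (R)-(−)-carvone, (5R)-2-methyl-5-(prop-1-en-2-yl)cyclohex-2-en-1-one | CC1=CC[C@H](CC1=O)C(C)=C | starting material
2 | 1-chloro-3-iodopropane | ClCCCI | starting material
3 | (5R,6S)-6-(3-chloropropyl)-2-methyl-5-(prop-1-en-2-yl)cyclohex-2-en-1-one (trans, major C6 epimer) | O=C1C(C)=CC[C@@H](C(C)=C)[C@@H]1CCCCl | intermediate
4 | (5S,6R)-6-(3-chloropropyl)-2,6-dimethyl-5-(prop-1-en-2-yl)cyclohex-2-en-1-one (6-methyl trans to isopropenyl) | O=C1C(C)=CC[C@@H](C(C)=C)[C@@]1(C)CCCCl | intermediate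
5 | (1R,3R,4S,6R)-3-(3-chloropropyl)-1,3-dimethyl-4-(prop-1-en-2-yl)-7-oxabicyclo[4.1.0]heptan-2-one (oxirane anti to isopropenyl) | O=C1[C@]2(C)O[C@@H]2C[C@@H](C(C)=C)[C@@]1(C)CCCCl | intermediate
6 | (2R,3S)-2-(3-chloropropyl)-2-methyl-5-oxo-3-(prop-1-en-2-yl)pentanoic acid | OC(=O)[C@](C)(CCCCl)[C@@H](CC=O)C(C)=C | intermediate
7 | (2R,3S)-2-(3-chloropropyl)-2-methyl-3-(prop-1-en-2-yl)hex-5-enoic acid | OC(=O)[C@](C)(CCCCl)[C@@H](CC=C)C(C)=C | intermediate
8 | Meldrum's acid (2,2-dimethyl-1,3-dioxane-4,6-dione) | CC1(C)OC(=O)CC(=O)O1 | starting material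
9 | 2-(trimethylsilyl)ethanol | C[Si](C)(C)CCO | starting material
10 | 5-[(2R,3S)-2-(3-chloropropyl)-2-methyl-3-(prop-1-en-2-yl)hex-5-enoyl]-2,2-dimethyl-1,3-dioxane-4,6-dione (acyl Meldrum's acid) | CC1(C)OC(=O)C(C(=O)[C@](C)(CCCCl)[C@@H](CC=C)C(C)=C)C(=O)O1 | intermediate (not isolated)
11 | 2-(trimethylsilyl)ethyl (4R,5S)-4-(3-chloropropyl)-4-methyl-3-oxo-5-(prop-1-en-2-yl)oct-7-enoate | C[Si](C)(C)CCOC(=O)CC(=O)[C@](C)(CCCCl)[C@@H](CC=C)C(C)=C | intermediate
12 | 2-(trimethylsilyl)ethyl (3R)-3-methyl-3-[(3S)-2-methylhexa-1,5-dien-3-yl]-2-oxocyclohexane-1-carboxylate (C4 of the labdane frame unfixed: epimers and enol) | C[Si](C)(C)CCOC(=O)C1CCC[C@](C)([C@@H](CC=C)C(C)=C)C1=O | intermediate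
13 | 2-(trimethylsilyl)ethyl (3R)-3-methyl-3-[(3S)-2-methylhexa-1,5-dien-3-yl]-2-{[(trifluoromethyl)sulfonyl]oxy}cyclohex-1-ene-1-carboxylate | C[Si](C)(C)CCOC(=O)C1=C(OS(=O)(=O)C(F)(F)F)[C@@](C)([C@@H](CC=C)C(C)=C)CCC1 | intermediate
14 | 2-(trimethylsilyl)ethyl (3R)-2,3-dimethyl-3-[(3S)-2-methylhexa-1,5-dien-3-yl]cyclohex-1-ene-1-carboxylate | C[Si](C)(C)CCOC(=O)C1=C(C)[C@@](C)([C@@H](CC=C)C(C)=C)CCC1 | intermediate
15 | 2-(trimethylsilyl)ethyl (3R)-3-[(3R)-2-(hydroxymethyl)hexa-1,5-dien-3-yl]-2,3-dimethylcyclohex-1-ene-1-carboxylate | C[Si](C)(C)CCOC(=O)C1=C(C)[C@@](C)([C@@H](CC=C)C(=C)CO)CCC1 | intermediate (not isolated)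
16 | 2-(trimethylsilyl)ethyl (3R)-3-[(3R)-2-formylhexa-1,5-dien-3-yl]-2,3-dimethylcyclohex-1-ene-1-carboxylate | C[Si](C)(C)CCOC(=O)C1=C(C)[C@@](C)([C@@H](CC=C)C(=C)C=O)CCC1 | intermediate
17 | 2-(trimethylsilyl)ethyl (4aR,5R,7S)-7-hydroxy-4a-methyl-6-methylidene-5-(prop-2-en-1-yl)-2,3,4,4a,5,6,7,8-octahydronaphthalene-1-carboxylate (7β-OH) | C=CC[C@H]1C(=C)[C@@H](O)CC2=C(C(=O)OCC[Si](C)(C)C)CCC[C@]12C | intermediate
18 | 2-(trimethylsilyl)ethyl (1S,4aR,5R,7S,8aR)-7-hydroxy-1,4a-dimethyl-6-methylidene-5-(prop-2-en-1-yl)decahydronaphthalene-1-carboxylate (7β-OH, trans-decalin) | C=CC[C@H]1C(=C)[C@@H](O)C[C@@H]2[C@]1(C)CCC[C@]2(C)C(=O)OCC[Si](C)(C)C | intermediate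
19 | 2-(trimethylsilyl)ethyl (1S,4aR,5R,7R,8aR)-7-(acetyloxy)-1,4a-dimethyl-6-methylidene-5-(prop-2-en-1-yl)decahydronaphthalene-1-carboxylate (7α-OAc) | C=CC[C@H]1C(=C)[C@H](OC(C)=O)C[C@@H]2[C@]1(C)CCC[C@]2(C)C(=O)OCC[Si](C)(C)C | intermediate
20 | methacrolein (2-methylprop-2-enal) | CC(=C)C=O | starting material
21 | 2-(trimethylsilyl)ethyl (1S,4aR,5R,7R,8aR)-7-(acetyloxy)-1,4a-dimethyl-6-methylidene-5-[(2E)-3-methyl-4-oxobut-2-en-1-yl]decahydronaphthalene-1-carboxylate | O=C/C(C)=C/C[C@H]1C(=C)[C@H](OC(C)=O)C[C@@H]2[C@]1(C)CCC[C@]2(C)C(=O)OCC[Si](C)(C)C | intermediate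
22 | 2-(trimethylsilyl)ethyl (1S,4aR,5R,7R,8aR)-7-(acetyloxy)-1,4a-dimethyl-6-methylidene-5-[(2E)-3-methylpenta-2,4-dien-1-yl]decahydronaphthalene-1-carboxylate | C=C/C(C)=C/C[C@H]1C(=C)[C@H](OC(C)=O)C[C@@H]2[C@]1(C)CCC[C@]2(C)C(=O)OCC[Si](C)(C)C | intermediate
23 | (1S,4aR,5R,7R,8aR)-7-(acetyloxy)-1,4a-dimethyl-6-methylidene-5-[(2E)-3-methylpenta-2,4-dien-1-yl]decahydronaphthalene-1-carboxylic acid | C=C/C(C)=C/C[C@H]1C(=C)[C@H](OC(C)=O)C[C@@H]2[C@]1(C)CCC[C@]2(C)C(=O)O | target

**Step count and risks**

Total steps: 16. Longest linear sequence: 16 steps from (R)-carvone; all other inputs are commercial.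

Most likely to fail:

Step 11 (ring B closure). The extended enolate may attack through C4 instead of C6, the hindered aluminium-bound ester may not be deprotonated, or the facial selectivity at C7 may be poor. The fallback replaces the enolate addition by a Lewis acid carbonyl–ene reaction. It sets out from the allylic alcohol 15, which would then be isolated. Deprotonation with LiN(i-Pr)2 (2.2 equiv, THF/DMPU, −78 °C) and kinetic protonation with acetic acid would move the double bond out of conjugation to the exocyclic-methylene ester F1 (C5=C6, hydrogen on C4). MnO2 would give the aldehyde F2. Me2AlCl (CH2Cl2, −78 °C) would then close ring B through C6–C7 by an intramolecular carbonyl–ene reaction, the tether sitting on the central ene carbon C5. The C4 hydrogen is handed to the aldehyde oxygen and the C4=C5 double bond returns to conjugation, an arrangement that should place the oxygen axial and give the 7α-hydroxy enoate F3. Reductive methylation as in step 12 would give the 7α-alcohol F4, and acetylation (Ac2O, pyridine, DMAP) in place of step 13 comes back to the route at 19.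

Step 13 (inversion at C7). Acetate may attack at C17 with allylic transposition (SN2′), or the activated alcohol may eliminate. The fallback inverts by oxidation and catalyst-controlled reduction. It sets out from 18: Dess–Martin periodinane would give the α-methylene ketone F5. A Corey–Bakshi–Shibata 1,2-reduction, with the oxazaborolidine enantiomer chosen to deliver hydride to the β-face (BH3·SMe2, −40 °C), would give the 7α-alcohol F4 already met above. Acetylation (Ac2O, pyridine, DMAP) comes back to the route at 19.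

Step 12 (reductive methylation). The allylic C7–O bond may be hydrogenolysed, the alkoxide may be methylated on oxygen, or facial control at C4 may be poor under dissolving-metal conditions. The fallback separates reduction and alkylation. It sets out from 17: SmI2/HMPA/t-BuOH (THF, rt) would reduce the enoate by single-electron transfer to the trans-fused saturated ester F6 (C4 epimers). Its dianion (LiN(i-Pr)2, 2.2 equiv, THF, −78 °C) would then be methylated at C4 from the equatorial face with one equivalent of MeI, coming back to the route at 18.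

Further compounds
F1 | step 11 | 2-(trimethylsilyl)ethyl (3R)-3-[(3R)-2-(hydroxymethyl)hexa-1,5-dien-3-yl]-3-methyl-2-methylidenecyclohexane-1-carboxylate (C4 epimers) | C[Si](C)(C)CCOC(=O)C1CCC[C@](C)([C@@H](CC=C)C(=C)CO)C1=C
F2 | step 11 | 2-(trimethylsilyl)ethyl (3R)-3-[(3R)-2-formylhexa-1,5-dien-3-yl]-3-methyl-2-methylidenecyclohexane-1-carboxylate (C4 epimers) | C[Si](C)(C)CCOC(=O)C1CCC[C@](C)([C@@H](CC=C)C(=C)C=O)C1=C
F3 | step 11 | 2-(trimethylsilyl)ethyl (4aR,5R,7R)-7-hydroxy-4a-methyl-6-methylidene-5-(prop-2-en-1-yl)-2,3,4,4a,5,6,7,8-octahydronaphthalene-1-carboxylate (7α-OH epimer of 17) | C=CC[C@H]1C(=C)[C@H](O)CC2=C(C(=O)OCC[Si](C)(C)C)CCC[C@]12C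
F4 | step 11 | 2-(trimethylsilyl)ethyl (1S,4aR,5R,7R,8aR)-7-hydroxy-1,4a-dimethyl-6-methylidene-5-(prop-2-en-1-yl)decahydronaphthalene-1-carboxylate (7α-OH epimer of 18) | C=CC[C@H]1C(=C)[C@H](O)C[C@@H]2[C@]1(C)CCC[C@]2(C)C(=O)OCC[Si](C)(C)C
F5 | step 13 | 2-(trimethylsilyl)ethyl (1S,4aR,5R,8aR)-1,4a-dimethyl-6-methylidene-7-oxo-5-(prop-2-en-1-yl)decahydronaphthalene-1-carboxylate | C=CC[C@H]1C(=C)C(=O)C[C@@H]2[C@]1(C)CCC[C@]2(C)C(=O)OCC[Si](C)(C)C
F6 | step 12 | 2-(trimethylsilyl)ethyl 7β-hydroxy-4a-methyl-6-methylidene-5-(prop-2-en-1-yl)decahydronaphthalene-1-carboxylate (trans-fused, 5α-H, C4 epimers, no C18 methyl) | C=CC[C@H]1C(=C)[C@@H](O)C[C@@H]2[C@]1(C)CCCC2C(=O)OCC[Si](C)(C)C
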